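**Retrosynthetic overview**
1. The butenolide is closed last: intramolecular Wittig reaction of an α-hydroxy ketone with Ph3P=C=C=O. The hydroxy ketone comes from the methyl ketone of (E)-geranylacetone, which also supplies both E-alkenes.
2. The ring C2-methyl and C2=C3 alkene come from methylation of the enol triflate of an α-quaternary cyclohexanone.
3. Key disconnection, ring C1–CH2: (3R)-2-bromo-3-methylcyclohexanone acts as an enolonium (α-keto cation) equivalent towards the B-alkyl-9-BBN of the whole side chain (1,2-boronate shift). The regiodefined enolate released in the same flask is methylated anti to the C3 methyl, which sets the quaternary centre.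
4. The C6 stereocentre comes from Cu-catalysed asymmetric conjugate addition of Me2Zn to cyclohex-2-en-1-one; the side-chain triene comes from SeO2 oxidation and Wittig methylenation.
5. Ring order: the carbocycle is bought and only decorated; the butenolide is the only ring formed, in the last step.

Assumptions: geranylacetone is bought as the E isomer. Target ring numbering: C1 = quaternary carbon, C2 = methyl-bearing sp2 carbon, C6 = CH(CH3). Ligand L = O,O′-[(R)-1,1′-binaphthalene-2,2′-diyl] N,N-bis[(S)-1-phenylethyl]phosphoramidite.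

**Step 1**
Reactants: 1 (5E)-6,10-dimethylundeca-5,9-dien-2-one ((E)-geranylacetone)
Product: 2 2-[(3E)-4,8-dimethylnona-3,7-dien-1-yl]-2-methyl-1,3-dioxolane
Conditions: HOCH2CH2OH (3 eq), PPTS (5 mol %), benzene, reflux, Dean–Stark
Reagents that add atoms: ethylene glycol OCCO
Why: acid-catalysed ketalisation masks the methyl ketone against the borane, organolithium and amide bases used later, and the trisubstituted alkenes tolerate PPTS.

**Step 2**
Reactants: 2 2-[(3E)-4,8-dimethylnona-3,7-dien-1-yl]-2-methyl-1,3-dioxolane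
Product: 4 (2E,6E)-2,6-dimethyl-9-(2-methyl-1,3-dioxolan-2-yl)nona-2,6-dienal, via allylic alcohol 3 (not isolated)
Conditions: SeO2 (0.2 eq), t-BuOOH (3 eq), salicylic acid (0.1 eq), CH2Cl2, rt; crude, then MnO2 (15 eq), CH2Cl2, rt
Reagents that add atoms: tert-butyl hydroperoxide CC(C)(C)OO; selenium dioxide O=[Se]=O (relays the oxygen atom)
Why: SeO2 allylic oxidation (ene reaction then 2,3-sigmatropic shift) attacks only the terminal E-methyl of the gem-dimethyl alkene, so the new trisubstituted alkene is E, and MnO2 takes the allylic alcohol on to the enal.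

**Step 3**
Reactants: 4 (2E,6E)-2,6-dimethyl-9-(2-methyl-1,3-dioxolan-2-yl)nona-2,6-dienal
Product: 5 2-[(3E,7E)-4,8-dimethyldeca-3,7,9-trien-1-yl]-2-methyl-1,3-dioxolane
Conditions: Ph3PCH3Br (1.3 eq), KOt-Bu (1.25 eq), THF, 0 °C→rt
Reagents that add atoms: methyltriphenylphosphonium bromide C[P+](c1ccccc1)(c1ccccc1)c1ccccc1.[Br-]
Why: Wittig methylenation of the enal gives the terminal diene without touching the alkene geometry.

**Step 4**
Reactants: 6 cyclohex-2-en-1-one
Product: 9 (3R)-2-bromo-3-methylcyclohexan-1-one as a mixture of C2 epimers, via zinc enolate 7 (not isolated), via silyl enol ether 8 (not isolated)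
Conditions: Me2Zn (1.4 eq), Cu(OTf)2 (1 mol %), L (2 mol %), toluene, −30 °C; TMSOTf (1.4 eq), −30→0 °C; volatiles removed; NBS (1.05 eq), THF, −78 °C
Reagents that add atoms: dimethylzinc C[Zn]C; N-bromosuccinimide O=C1CCC(=O)N1Br
Why: Cu/phosphoramidite asymmetric conjugate addition sets the 3R centre (the future ring C6), silyl trapping keeps the enolate regiochemistry, and electrophilic bromination of the silyl enol ether puts bromine on C2 only. The ligand antipode is the mirror image of the one that gives (S)-3-alkylcyclohexanones; the sense is checked by hydrolysing an aliquot of 8 to (R)-(+)-3-methylcyclohexanone.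

**Step 5 (key step)**
Reactants: 5 2-[(3E,7E)-4,8-dimethyldeca-3,7,9-trien-1-yl]-2-methyl-1,3-dioxolane; 9 (3R)-2-bromo-3-methylcyclohexan-1-one
Product: 13 (2R,3R)-2-[(3E,7E)-3,7-dimethyl-10-(2-methyl-1,3-dioxolan-2-yl)deca-3,7-dien-1-yl]-2,3-dimethylcyclohexan-1-one, via B-alkyl-9-BBN 10 (not isolated), via enol borinate 11 (not isolated), via lithium enolate 12 (not isolated)
Conditions: 5 (1.05 eq), 9-BBN (1.0 eq), THF, 0 °C→rt; then 9 (1.0 eq), KOC6H3-2,6-(t-Bu)2 (1.0 eq), THF, 0 °C; then MeLi (2.1 eq), −78 °C; MeI (4 eq), DMPU, −78→0 °C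
Reagents that add atoms: iodomethane CI
Why: Proposed new method: 9-BBN adds only to the terminal vinyl group of the diene (anti-Markovnikov, as in homoallylic borane preparations). The hindered phenoxide then reversibly forms the α-bromo enolate of 9, which binds the borane; the primary B-alkyl group migrates from boron to C2 with loss of bromide (1,2-boronate shift, Brown α-alkylation of α-bromo ketones with B-alkyl-9-BBN). The α-bromo ketone thus serves as an enolonium equivalent that joins the ketone α-carbon to a nucleophilic alkylborane carbon. What is new is that the regiodefined enol borinate is not protonated: MeLi (one equivalent consumed by the phenol) opens it to the C1=C2 lithium enolate, as in the known release of lithium enolates from enol borinates by alkyllithiums and in enoxyborate alkylations. MeI then attacks C2 anti to the pseudoaxial C3 methyl (A(1,2) strain control), giving the 2R quaternary centre with the two methyls trans.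

**Step 6**
Reactants: 13 (2R,3R)-2-[(3E,7E)-3,7-dimethyl-10-(2-methyl-1,3-dioxolan-2-yl)deca-3,7-dien-1-yl]-2,3-dimethylcyclohexan-1-one
Product: 15 (5R,6R)-6-[(3E,7E)-3,7-dimethyl-10-(2-methyl-1,3-dioxolan-2-yl)deca-3,7-dien-1-yl]-5,6-dimethylcyclohex-1-en-1-yl trifluoromethanesulfonate, via potassium enolate 14 (not isolated)
Conditions: KN(SiMe3)2 (1.2 eq), THF, −78 °C; PhNTf2 (1.25 eq), −78→0 °C
Reagents that add atoms: N-phenylbis(trifluoromethanesulfonimide) O=S(=O)(N(c1ccccc1)S(=O)(=O)C(F)(F)F)C(F)(F)F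
Why: enol triflate formation; the ketone can enolise only towards the CH2 side because the other α-carbon is quaternary, so the alkene position is fixed and no stereocentre is at risk.

**Step 7**
Reactants: 15 (5R,6R)-6-[(3E,7E)-3,7-dimethyl-10-(2-methyl-1,3-dioxolan-2-yl)deca-3,7-dien-1-yl]-5,6-dimethylcyclohex-1-en-1-yl trifluoromethanesulfonate
Product: 16 2-{(3E,7E)-4,8-dimethyl-10-[(1R,6R)-1,2,6-trimethylcyclohex-2-en-1-yl]deca-3,7-dien-1-yl}-2-methyl-1,3-dioxolane
Conditions: MeZnCl (3 eq), Pd(PPh3)4 (5 mol %), THF, 60 °C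
Reagents that add atoms: methylzinc chloride C[Zn]Cl
Why: Negishi cross-coupling replaces the triflate by methyl with retention of the alkene position, giving the 1,2,6-trimethylcyclohex-2-enyl ring; the ketal and isolated alkenes are inert.

**Step 8**
Reactants: 16 2-{(3E,7E)-4,8-dimethyl-10-[(1R,6R)-1,2,6-trimethylcyclohex-2-en-1-yl]deca-3,7-dien-1-yl}-2-methyl-1,3-dioxolane
Product: 17 (5E,9E)-6,10-dimethyl-12-[(1R,6R)-1,2,6-trimethylcyclohex-2-en-1-yl]dodeca-5,9-dien-2-one
Conditions: PPTS (0.2 eq), acetone–H2O 10:1, 55 °C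
Reagents that add atoms: water O
Why: mild acid-catalysed transketalisation/hydrolysis frees the methyl ketone without isomerising the trisubstituted alkenes.

**Step 9**
Reactants: 17 (5E,9E)-6,10-dimethyl-12-[(1R,6R)-1,2,6-trimethylcyclohex-2-en-1-yl]dodeca-5,9-dien-2-one
Product: 19 (5E,9E)-1-hydroxy-6,10-dimethyl-12-[(1R,6R)-1,2,6-trimethylcyclohex-2-en-1-yl]dodeca-5,9-dien-2-one, via lithium enolate 18 (not isolated)
Conditions: LiN(i-Pr)2 (1.1 eq), THF, −78 °C (ketone added to base); 2-(phenylsulfonyl)-3-phenyloxaziridine (1.3 eq), −78 °C; NH4Cl aq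
Reagents that add atoms: 2-(phenylsulfonyl)-3-phenyloxaziridine O=S(=O)(N1OC1c1ccccc1)c1ccccc1
Why: kinetic deprotonation takes place at the methyl group, and Davis oxaziridine hydroxylation of the enolate delivers oxygen without touching the three trisubstituted alkenes, as a peracid would.

**Step 10**
Reactants: 19 (5E,9E)-1-hydroxy-6,10-dimethyl-12-[(1R,6R)-1,2,6-trimethylcyclohex-2-en-1-yl]dodeca-5,9-dien-2-one
Product: 21 4-{(3E,7E)-4,8-dimethyl-10-[(1R,6R)-1,2,6-trimethylcyclohex-2-en-1-yl]deca-3,7-dien-1-yl}furan-2(5H)-one, via acyl ylide 20 (not isolated)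
Conditions: Ph3P=C=C=O (1.3 eq), toluene, 100 °C
Reagents that add atoms: (triphenylphosphoranylidene)ketene O=C=C=P(c1ccccc1)(c1ccccc1)c1ccccc1
Why: the hydroxyl adds to the ketene of the Bestmann ylide to give an ester ylide, which closes on the adjacent ketone by intramolecular Wittig reaction to the 4-substituted butenolide; no stereocentre is involved.

**Compound list**
1 | (5E)-6,10-dimethylundeca-5,9-dien-2-one | CC(C)=CCC/C(C)=C/CCC(C)=O | starting material
2 | 2-[(3E)-4,8-dimethylnona-3,7-dien-1-yl]-2-methyl-1,3-dioxolane | CC(C)=CCC/C(C)=C/CCC1(C)OCCO1 | intermediate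
3 | (2E,6E)-2,6-dimethyl-9-(2-methyl-1,3-dioxolan-2-yl)nona-2,6-dien-1-ol | OC/C(C)=C/CC/C(C)=C/CCC1(C)OCCO1 | intermediate (not isolated)
4 | (2E,6E)-2,6-dimethyl-9-(2-methyl-1,3-dioxolan-2-yl)nona-2,6-dienal | O=C/C(C)=C/CC/C(C)=C/CCC1(C)OCCO1 | intermediate
5 | 2-[(3E,7E)-4,8-dimethyldeca-3,7,9-trien-1-yl]-2-methyl-1,3-dioxolane | C=C/C(C)=C/CC/C(C)=C/CCC1(C)OCCO1 | intermediate
6 | cyclohex-2-en-1-one | O=C1C=CCCC1 | starting material
7 | methylzinc (3R)-3-methylcyclohex-1-en-1-olate | C[Zn]OC1=C[C@H](C)CCC1 | intermediate (not isolated)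
8 | trimethyl{[(3R)-3-methylcyclohex-1-en-1-yl]oxy}silane | C[Si](C)(C)OC1=C[C@H](C)CCC1 | intermediate (not isolated)
9 | (3R)-2-bromo-3-methylcyclohexan-1-one (C2 epimers) | O=C1CCC[C@@H](C)C1Br | intermediate
10 | 9-[(3E,7E)-3,7-dimethyl-10-(2-methyl-1,3-dioxolan-2-yl)deca-3,7-dien-1-yl]-9-borabicyclo[3.3.1]nonane | B1(C2CCCC1CCC2)CC/C(C)=C/CC/C(C)=C/CCC3(C)OCCO3 | intermediate (not isolated)
11 | 9-({(3R)-2-[(3E,7E)-3,7-dimethyl-10-(2-methyl-1,3-dioxolan-2-yl)deca-3,7-dien-1-yl]-3-methylcyclohex-1-en-1-yl}oxy)-9-borabicyclo[3.3.1]nonane | B1(C2CCCC1CCC2)OC4=C(CC/C(C)=C/CC/C(C)=C/CCC3(C)OCCO3)[C@H](C)CCC4 | intermediate (not isolated)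
12 | lithium (3R)-2-[(3E,7E)-3,7-dimethyl-10-(2-methyl-1,3-dioxolan-2-yl)deca-3,7-dien-1-yl]-3-methylcyclohex-1-en-1-olate | [Li]OC1=C(CC/C(C)=C/CC/C(C)=C/CCC2(C)OCCO2)[C@H](C)CCC1 | intermediate (not isolated)
13 | (2R,3R)-2-[(3E,7E)-3,7-dimethyl-10-(2-methyl-1,3-dioxolan-2-yl)deca-3,7-dien-1-yl]-2,3-dimethylcyclohexan-1-one | O=C1CCC[C@@H](C)[C@@]1(C)CC/C(C)=C/CC/C(C)=C/CCC2(C)OCCO2 | intermediate
14 | potassium (5R,6R)-6-[(3E,7E)-3,7-dimethyl-10-(2-methyl-1,3-dioxolan-2-yl)deca-3,7-dien-1-yl]-5,6-dimethylcyclohex-1-en-1-olate | [K]OC1=CCC[C@@H](C)[C@@]1(C)CC/C(C)=C/CC/C(C)=C/CCC2(C)OCCO2 | intermediate (not isolated)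
15 | (5R,6R)-6-[(3E,7E)-3,7-dimethyl-10-(2-methyl-1,3-dioxolan-2-yl)deca-3,7-dien-1-yl]-5,6-dimethylcyclohex-1-en-1-yl trifluoromethanesulfonate | O=S(=O)(OC1=CCC[C@@H](C)[C@@]1(C)CC/C(C)=C/CC/C(C)=C/CCC2(C)OCCO2)C(F)(F)F | intermediate
16 | 2-{(3E,7E)-4,8-dimethyl-10-[(1R,6R)-1,2,6-trimethylcyclohex-2-en-1-yl]deca-3,7-dien-1-yl}-2-methyl-1,3-dioxolane | CC1=CCC[C@@H](C)[C@@]1(C)CC/C(C)=C/CC/C(C)=C/CCC2(C)OCCO2 | intermediate
17 | (5E,9E)-6,10-dimethyl-12-[(1R,6R)-1,2,6-trimethylcyclohex-2-en-1-yl]dodeca-5,9-dien-2-one | CC1=CCC[C@@H](C)[C@@]1(C)CC/C(C)=C/CC/C(C)=C/CCC(C)=O | intermediate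
18 | lithium (5E,9E)-6,10-dimethyl-12-[(1R,6R)-1,2,6-trimethylcyclohex-2-en-1-yl]dodeca-1,5,9-trien-2-olate | CC1=CCC[C@@H](C)[C@@]1(C)CC/C(C)=C/CC/C(C)=C/CCC(=C)O[Li] | intermediate (not isolated)
19 | (5E,9E)-1-hydroxy-6,10-dimethyl-12-[(1R,6R)-1,2,6-trimethylcyclohex-2-en-1-yl]dodeca-5,9-dien-2-one | CC1=CCC[C@@H](C)[C@@]1(C)CC/C(C)=C/CC/C(C)=C/CCC(=O)CO | intermediate
20 | (5E,9E)-6,10-dimethyl-2-oxo-12-[(1R,6R)-1,2,6-trimethylcyclohex-2-en-1-yl]dodeca-5,9-dien-1-yl (triphenyl-λ5-phosphanylidene)acetate | CC1=CCC[C@@H](C)[C@@]1(C)CC/C(C)=C/CC/C(C)=C/CCC(=O)COC(=O)C=P(c2ccccc2)(c2ccccc2)c2ccccc2 | intermediate (not isolated)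
21 | 4-{(3E,7E)-4,8-dimethyl-10-[(1R,6R)-1,2,6-trimethylcyclohex-2-en-1-yl]deca-3,7-dien-1-yl}furan-2(5H)-one | CC1=CCC[C@@H](C)[C@@]1(C)CC/C(C)=C/CC/C(C)=C/CCC1=CC(=O)OC1 | target

**Count**
Total steps: 10. Longest linear sequence: 9 steps (steps 1, 2, 3, 5, 6, 7, 8, 9, 10 from geranylacetone); step 4 is a one-step side branch from cyclohexenone.

**Three steps most likely to fail**

Step 5. The hindered secondary α-bromo ketone may eliminate or undergo Favorskii rearrangement instead of the boronate shift, or the phenol may protonate the enol borinate before MeLi opens it, which would lose the regiocontrol of the methylation. The fallback sets out from cyclohex-2-en-1-one 6 and borane 10 and comes back at ketone 13. The union is moved to the sp2 α-carbon and the stereocentres are set afterwards. Compound 6 is iodinated (I2, K2CO3, cat. DMAP, THF–H2O) to 2-iodocyclohex-2-en-1-one F1. B-alkyl Suzuki–Miyaura coupling of F1 with 10 (PdCl2(dppf), AsPh3, Cs2CO3, DMF–THF–H2O, rt) gives 2-[(3E,7E)-3,7-dimethyl-10-(2-methyl-1,3-dioxolan-2-yl)deca-3,7-dien-1-yl]cyclohex-2-en-1-one F2. Cu-catalysed asymmetric conjugate addition of AlMe3 (Cu thiophene-2-carboxylate CuO2C-C4H3S, chiral phosphoramidite, Et2O, −30 °C) gives dimethylaluminium (3R)-2-[(3E,7E)-3,7-dimethyl-10-(2-methyl-1,3-dioxolan-2-yl)deca-3,7-dien-1-yl]-3-methylcyclohex-1-en-1-olate F3. After activation with MeLi, F3 is methylated by MeI anti to the new methyl to give 13.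

Step 9. The methyl-ketone enolate may give regioisomeric hydroxylation, aldol products or imine adducts with the oxaziridine by-product. The fallback sets out from methyl ketone 17 and comes back at target 21, avoiding the hydroxy ketone altogether. LiN(SiMe3)2 then CF3CO2CH2CF3 acylates the methyl side to (7E,11E)-1,1,1-trifluoro-8,12-dimethyl-14-[(1R,6R)-1,2,6-trimethylcyclohex-2-en-1-yl]tetradeca-7,11-diene-2,4-dione F4. MsN3, Et3N, H2O in MeCN (detrifluoroacetylative diazo transfer) gives (5E,9E)-1-diazo-6,10-dimethyl-12-[(1R,6R)-1,2,6-trimethylcyclohex-2-en-1-yl]dodeca-5,9-dien-2-one F5. Rh2(OAc)4-catalysed O–H insertion with diethylphosphonoacetic acid gives (5E,9E)-6,10-dimethyl-2-oxo-12-[(1R,6R)-1,2,6-trimethylcyclohex-2-en-1-yl]dodeca-5,9-dien-1-yl (diethoxyphosphoryl)acetate F6. Intramolecular Horner–Wadsworth–Emmons reaction (LiCl, DBU, MeCN) closes the butenolide to 21.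

Step 7. Oxidative addition and transmetalation at a vinyl triflate flanked by a quaternary carbon may be slow, leading to triflate hydrolysis or reduction. The fallback sets out from ketone 13 and comes back at 16 by carbonyl addition and elimination instead of cross-coupling. MeLi with CeCl3 (THF, −78 °C) adds to 13 to give (2R,3R)-2-[(3E,7E)-3,7-dimethyl-10-(2-methyl-1,3-dioxolan-2-yl)deca-3,7-dien-1-yl]-1,2,3-trimethylcyclohexan-1-ol F7 as a mixture of C1 epimers. Dehydration (SOCl2, pyridine, 0 °C, or Burgess reagent) gives 16. The only ring β-hydrogens are on the CH2 side, so the endocyclic alkene can form in one position only; the exocyclic methylene isomer is the by-product to separate.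

**Further compounds**
F1 | step 5 | 2-iodocyclohex-2-en-1-one | O=C1CCCC=C1I
F2 | step 5 | 2-[(3E,7E)-3,7-dimethyl-10-(2-methyl-1,3-dioxolan-2-yl)deca-3,7-dien-1-yl]cyclohex-2-en-1-one | O=C1CCCC=C1CC/C(C)=C/CC/C(C)=C/CCC2(C)OCCO2
F3 | step 5 | dimethylaluminium (3R)-2-[(3E,7E)-3,7-dimethyl-10-(2-methyl-1,3-dioxolan-2-yl)deca-3,7-dien-1-yl]-3-methylcyclohex-1-en-1-olate | C[Al](C)OC1=C(CC/C(C)=C/CC/C(C)=C/CCC2(C)OCCO2)[C@H](C)CCC1
F4 | step 9 | (7E,11E)-1,1,1-trifluoro-8,12-dimethyl-14-[(1R,6R)-1,2,6-trimethylcyclohex-2-en-1-yl]tetradeca-7,11-diene-2,4-dione | CC1=CCC[C@@H](C)[C@@]1(C)CC/C(C)=C/CC/C(C)=C/CCC(=O)CC(=O)C(F)(F)F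
F5 | step 9 | (5E,9E)-1-diazo-6,10-dimethyl-12-[(1R,6R)-1,2,6-trimethylcyclohex-2-en-1-yl]dodeca-5,9-dien-2-one | CC1=CCC[C@@H](C)[C@@]1(C)CC/C(C)=C/CC/C(C)=C/CCC(=O)C=[N+]=[N-]
F6 | step 9 | (5E,9E)-6,10-dimethyl-2-oxo-12-[(1R,6R)-1,2,6-trimethylcyclohex-2-en-1-yl]dodeca-5,9-dien-1-yl (diethoxyphosphoryl)acetate | CC1=CCC[C@@H](C)[C@@]1(C)CC/C(C)=C/CC/C(C)=C/CCC(=O)COC(=O)CP(=O)(OCC)OCC
F7 | step 7 | (2R,3R)-2-[(3E,7E)-3,7-dimethyl-10-(2-methyl-1,3-dioxolan-2-yl)deca-3,7-dien-1-yl]-1,2,3-trimethylcyclohexan-1-ol (C1 epimers) | CC1(O)CCC[C@@H](C)[C@@]1(C)CC/C(C)=C/CC/C(C)=C/CCC2(C)OCCO2
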